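Amounts first: at 1.3 equiv of partner the substrate is the limiting reagent, so the meeting opened with the balance of the substrate charge.

| flask | substrate | partner | temperature | remark | time |
|---|---|---|---|---|---|
| amber | 0.42 M | 1.3 equiv | 32 °C | run made earlier |  |
| ochre | 0.92 M | 1.3 equiv | 49 °C | run made earlier |  |
| summer | 0.60 M | 1.30 equiv |  | at 25 °C throughout | 2.5 min |
| dawn | 0.30 M | 1.30 equiv |  | at 25 °C until 30 s, from then on at 55 °C | 2.5 min |

- amber (time / min: open intermediate / %, target / %, substrate / %): 0.200: 28.2, 1.7, 72.3; 0.333: 39.8, 1.8, 56.7; 0.500: 48.6, 4.8, 42.7; 0.833: 57.9, 13.9, 23.4; 1.50: 57.6, 30.9, 9.0; 2.50: 51.6, 41.4, 0.7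
- ochre (time / s: open intermediate / %, target / %, substrate / %): 10.0: 61.0, 15.8, 22.0; 15.0: 59.9, 26.1, 12.0; 25.0: 53.6, 36.1, 3.8; 30.0: 51.1, 39.1, 0.7; 40.0: 43.5, 39.5, 0.5; 50.0: 39.7, 41.1, 0.5

(standard deviation of a reading: 1 percentage point)

- where the amount of substrate changes, what is given in equivalents or mol% on it follows

- which one finishes higher in amount of open intermediate, in percent of the substrate charged ("neither" within 2 percentage points) (summer / dawn / neither)
- amount of open intermediate at the end, in percent of the substrate charged, summer
- amount of open intermediate at the end, in percent of the substrate charged, dawn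

The first speaker reported that the amber run at 2.50 min has 6.30% of the charge missing from substrate, open intermediate and target, and that in the ochre run at 50.0 s the same three leave 18.7% unaccounted for, which is more than in amber. She added that from 30.0 s to 50.0 s in ochre the open intermediate fell by 11 percentage points while target rose by 2 points, so she argued that most of that fall leads somewhere other than target.

The maker of the forecast put down summer as the higher flask, with 56% for summer and 10% for dawn, and allowed “perhaps more if the loss is bimolecular”.

The first speaker took up that allowance in a reckoning of her own. She assumed a second-order loss, so that the reciprocal of c(open intermediate) climbs steadily, and the same ochre stretch gives 0.0305 L mol⁻¹ s⁻¹, the loss constant, a reading that carries the scatter and the small flow to target. At a share of 61.0%, the first half-life by this loss is 58.3 s in ochre but 179 s at dawn's charge, longer than dawn's 120 s in the hot bath. Starting dawn at that share at the change of temperature, with the constant unscaled, she reckoned 36.5%, which differs from the forecast's 10% and stays below its 56% for summer, so the minutes kept summer.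

The flasks finish at 44.9% in summer and 45.6% in dawn, so the answer is neither.

    substrate → open intermediate (k = 0.0129 s⁻¹, Ea = 81.0 kJ mol⁻¹)
    partner → second intermediate (k = 0.0122 s⁻¹, Ea = 72.0 kJ mol⁻¹)
    open intermediate + second intermediate → target (k = 0.0280 L mol⁻¹ s⁻¹, Ea = 45.0 kJ mol⁻¹)
    2 open intermediate → homo product (k = 7.60 × 10⁻⁴ L mol⁻¹ s⁻¹, Ea = 79.0 kJ mol⁻¹)
    second intermediate → side product (k = 0.00708 s⁻¹, Ea = 92.0 kJ mol⁻¹)
    (constants at 25 °C)

Where the step from open intermediate to homo product is missing, the difference, summer minus dawn, is −36 points. Carrying dawn on from 45.6% to 25.0 min with the loss constant 0.0305 L mol⁻¹ s⁻¹ gives 6.87%, and dawn at that time holds 7.39% of open intermediate.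

Readings and results come from a simulation with constants of no real substance; the scatter is artificial.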